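We ask how much open intermediate is left over in four flasks that all get more partner (13.0 mM) than substrate (10 mM).

    substrate → open intermediate (k1 = 0.023 h⁻¹)
    partner → second intermediate (k2 = 0.091 h⁻¹)
    open intermediate + second intermediate → target (k3 = 2.5 M⁻¹ h⁻¹)
    2 second intermediate → homo product (k4 = 1.6 M⁻¹ h⁻¹)
    target ⇌ isomer of the product (K5 = 0.37, k5 = 0.013 h⁻¹)

all flasks: time 12 d

| run | substrate | partner | remark |
|---|---|---|---|
| winter | 10 mM (in portions, 3, over 10 d) | 13.0 mM | first portion at the start, last at 10 d |
| spring | 10 mM | 13.0 mM (fed, over 10 d) | all else is in the flask from the start; the feed brings no volume worth counting |
| dawn | 10 mM (fed, over 10 d) | 13.0 mM | all else is in the flask from the start; the feed brings no volume worth counting |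
| midnight | 10 mM | 13.0 mM | everything together at the start |

- two of one species on the left: rate k times its square, two consumed each time
- run time (winter): 12 d

- which flask leads in amount of target, in percent of the substrate charged ("all alike" within 1.5 percentage points) (winter / spring / dawn / midnight / all alike)
- how much target is there at the end, in percent of the substrate charged: winter
- how much target is there at the end, in percent of the substrate charged: spring
- how much target is there at the end, in percent of the substrate charged: dawn
- how much target is there at the end, in percent of the substrate charged: midnight

On paper there are 3.00 mM of partner to spare. Yet we shall reckon a leftover of open intermediate in spring, the flask we expect to do best.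

The two statements go together once we see that second intermediate has two exits. Let I and J be the concentrations of open and second intermediate, x the constant 2.5 M⁻¹ h⁻¹, h the constant 1.6 M⁻¹ h⁻¹. Per unit of J, the exits run at xI towards target and 2hJ towards homo product; we write b for 2h, which is 3.20 M⁻¹ h⁻¹.

In spring the feed brings 0.0542 mM h⁻¹. Substrate opens with a half-life of 1.26 d, short against the 10 d of feeding, so we hold I at 5.00 mM, half the charge. J then stands where the two exits together take the feed, at 2.60 mM. The share xI/(xI+2hJ) comes to 60.0%: this is the capture share φ, a selectivity.

The fraction left is one minus φ times partner over substrate, which we reckon at 22.0% of the substrate in spring. By this reckoning spring sends 5.20 mM of partner towards homo product, more than the surplus.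

Target and isomer relax with a half-life of 0.600 d, short against 12 d, so target is the captured part divided by 1.37. That gives 57.0% for spring.

In midnight partner goes faster than substrate. With J at 6.50 mM and I at 5.00 mM, φ is 37.5%, giving 35.6%.

Winter, with I at 1.67 mM, has φ of 16.7%. Dawn, with the 1.00 mM fed during one homo half-life of the partner's charge, has 10.7%. We therefore name spring.

The forecast gave 27% for winter, 51% for spring, 23% for dawn and 37% for midnight, with spring leading, a lower spring than ours, on the ground that slow feeding “suppresses its second-order homo-coupling”.

The simulation puts spring first, with 21.1% in winter, 54.0% in spring, 17.2% in dawn and 38.1% in midnight. Spring holds 27.2% open intermediate at 12.0 d, against our 22.0%. Now take the neighbour of spring charged with 17 mM of substrate. We reckon I at 8.50 mM, J at 1.97 mM, and φ at 77.2%. The fraction left is then 41.0% and target 43.1% of that larger charge. That neighbour ends with 40.2% open intermediate and 44.3% target.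

(The numbers were drawn at random within sensible limits; the rest is arithmetic.)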